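The chromone is cut at the aryl ether bond O1–C8a. In the benzo ring (ring A), C4a carries the C4 ketone and has C8a and C5 ortho and C7 para, so a 2,4,6-trifluoro-3,5-dimethylbenzoyl unit can supply all three oxygens by fluoride displacement. In the key step the enol oxygen of a 1-aryl-1,3-diketone attacks one of two equivalent ortho C–F carbons and closes the pyran-4-one ring (ring C) in one operation, leaving the C5 and C7 fluorides for later exchange against methoxide. The precursor is 1-(2,4,6-trifluoro-3,5-dimethylphenyl)hexadecane-1,3-dione, built from 1,3,5-trifluorobenzene by lithiation chemistry and one enolate acylation.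

Key step: step 4

Remark on the chemistry: the target is achiral, so no stereocontrol is needed; the diketone is made by acylating a preformed lithium enolate with the acid chloride, so that no alkoxide is released beside the activated C–F bonds before ring closure.

Step 1
Reactants: 1 1,3,5-trifluorobenzene; 2 iodomethane
Product: 6 1,3,5-trifluoro-2,4-dimethylbenzene, via 2,4,6-trifluorophenyllithium 3 (not isolated), via 2,4,6-trifluorotoluene 4 (not isolated), via 2,4,6-trifluoro-3-methylphenyllithium 5 (not isolated)
Conditions: n-BuLi (1.0 equiv), THF, −78 °C; MeI (1.0 equiv), −78 → −20 °C; n-BuLi (1.05 equiv), −78 °C; MeI (1.3 equiv), −78 °C → rt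
Reagents that add atoms: iodomethane, CI
Why: Every ring proton of 1 and of 4 lies between two fluorines and is the most acidic site, so deprotonation by n-BuLi (directed ortho-lithiation) raises no regiochemical question, and each aryllithium is methylated by SN2 attack on iodomethane at −78 °C, before LiF loss to an aryne can set in.

Step 2
Reactants: 6 1,3,5-trifluoro-2,4-dimethylbenzene; 7 N-methoxy-N-methylacetamide
Product: 10 1-(2,4,6-trifluoro-3,5-dimethylphenyl)ethan-1-one, via 2,4,6-trifluoro-3,5-dimethylphenyllithium 8 (not isolated), via lithium tetrahedral adduct 9 (not isolated)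
Conditions: n-BuLi (1.05 equiv), THF, −78 °C; then 7, −78 → 0 °C; 1 M HCl
Reagents that add atoms: N-methoxy-N-methylacetamide, CC(=O)N(C)OC
Why: The last ring proton of 6 is again flanked by two fluorines and is removed cleanly (directed ortho-lithiation), and aryllithium 8 adds to the amide to give the chelated adduct 9, which releases the ketone only on acidic work-up, so a second addition is excluded (Weinreb ketone synthesis).

Step 3
Reactants: 10 1-(2,4,6-trifluoro-3,5-dimethylphenyl)ethan-1-one; 11 tetradecanoyl chloride
Product: 14 1-(2,4,6-trifluoro-3,5-dimethylphenyl)hexadecane-1,3-dione, via lithium enolate 12 (not isolated), via lithium diketonate 13 (not isolated)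
Conditions: LiN(SiMe3)2 (2.2 equiv), THF, −78 °C; then 11 (1.0 equiv), −78 → −20 °C; cold 1 M HCl
Reagents that add atoms: tetradecanoyl chloride, CCCCCCCCCCCCCC(=O)Cl
Why: The methyl ketone is enolised irreversibly at −78 °C and enolate 12 is C-acylated by the acid chloride (crossed Claisen-type enolate acylation), while the second equivalent of base traps the product as the chelated diketonate 13, which in cold THF neither reacts further nor displaces fluoride.

Step 4
Reactants: 14 1-(2,4,6-trifluoro-3,5-dimethylphenyl)hexadecane-1,3-dione
Product: 17 5,7-difluoro-6,8-dimethyl-2-tridecyl-4H-chromen-4-one, via potassium enolate 15 (not isolated), via Meisenheimer adduct 16 (not isolated)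
Conditions: K2CO3 (2 equiv), DMF (0.05 M), 60 °C
Reagents that add atoms: none
Why: Carbonate converts 14 into the Z-enolate 15, whose oxygen on C3 of the chain adds to one of the two fluorine-bearing carbons ortho to the aryl ketone to give the anion 16, with the charge delocalised into the C4 carbonyl; loss of fluoride restores the arene and forms O1–C8a (intramolecular nucleophilic aromatic substitution by addition and elimination). The closest known reaction type is the base-mediated cyclisation of 1-(2-fluoroaryl)-1,3-diketones to chromones and flavones. Ring C closes in a six-membered mode that is 6-exo-trig with respect to the C8a–C8 π bond (equivalently a 6-endo-trig oxa-Michael addition to the C8a=C4a–C4=O unit), and both descriptions are favourable. No stereocentre appears in the product, since the sp3 carbon of 16 is transient. The step needs O-arylation over C-arylation and intramolecular over intermolecular attack: attack through carbon would have to form a four-membered ring, the Z-enolate holds its oxygen in a six-membered transition state beside the ortho fluoride, dilution disfavours attack on the para fluoride of a second molecule, and the mirror symmetry of the aryl group makes the two ortho fluorides identical.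

Step 5
Reactants: 17 5,7-difluoro-6,8-dimethyl-2-tridecyl-4H-chromen-4-one; 18 sodium methoxide
Product: 21 5,7-dimethoxy-6,8-dimethyl-2-tridecyl-4H-chromen-4-one, via 7-fluoro-5-methoxy monoether 19 (not isolated), via 5-fluoro-7-methoxy monoether 20 (not isolated)
Conditions: NaOMe (6 equiv), DMSO–MeOH (4:1), 80 °C; then 1 M HCl
Reagents that add atoms: sodium methoxide, [Na+].[O-]C
Why: The two remaining fluorides lie ortho (C5) and para (C7) to C4a and its carbonyl, so methoxide should displace them in two successive nucleophilic aromatic substitutions through whichever monoether (19 or 20) forms first; the small nucleophile tolerates the flanking methyl groups, methanol tempers deprotonation of the C2 side chain, and the acidic work-up recloses any pyranone opened reversibly by methoxide addition at C2.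

Step 6
Reactants: 21 5,7-dimethoxy-6,8-dimethyl-2-tridecyl-4H-chromen-4-one
Product: 23 5,7-dihydroxy-6,8-dimethyl-2-tridecyl-4H-chromen-4-one (target), via bis(dibromoboryl) ether 22 (not isolated)
Conditions: BBr3 (5 equiv), CH2Cl2, −78 °C → rt; then ice-water
Reagents that add atoms: none
Why: BBr3 coordinates each ether oxygen and bromide removes the methyl group by SN2 attack (Lewis acid-mediated cleavage of aryl methyl ethers), helped at C5 by chelation to the C4 carbonyl and at C7 by the high basicity of the twisted ether; the pyranone, the alkyl chain and the aryl methyl groups are inert, and water hydrolyses 22 to the diphenol.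

Compound list
1 | 1,3,5-trifluorobenzene | Fc1cc(F)cc(F)c1 | starting material
2 | iodomethane | CI | starting material
3 | 2,4,6-trifluorophenyllithium (not isolated) | [Li]c1c(F)cc(F)cc1F | intermediate
4 | 2,4,6-trifluorotoluene (not isolated) | Cc1c(F)cc(F)cc1F | intermediate
5 | 2,4,6-trifluoro-3-methylphenyllithium (not isolated) | [Li]c1c(F)c(C)c(F)cc1F | intermediate
6 | 1,3,5-trifluoro-2,4-dimethylbenzene | Cc1c(F)c(C)c(F)cc1F | intermediate
7 | N-methoxy-N-methylacetamide | CC(=O)N(C)OC | starting material
8 | 2,4,6-trifluoro-3,5-dimethylphenyllithium (not isolated) | [Li]c1c(F)c(C)c(F)c(C)c1F | intermediate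
9 | lithium 1-[methoxy(methyl)amino]-1-(2,4,6-trifluoro-3,5-dimethylphenyl)ethan-1-olate (racemic, not isolated) | CC(O[Li])(N(C)OC)c1c(F)c(C)c(F)c(C)c1F | intermediate
10 | 1-(2,4,6-trifluoro-3,5-dimethylphenyl)ethan-1-one | CC(=O)c1c(F)c(C)c(F)c(C)c1F | intermediate
11 | tetradecanoyl chloride | CCCCCCCCCCCCCC(=O)Cl | starting material
12 | lithium 1-(2,4,6-trifluoro-3,5-dimethylphenyl)ethen-1-olate (not isolated) | C=C(O[Li])c1c(F)c(C)c(F)c(C)c1F | intermediate
13 | lithium (Z)-1-oxo-1-(2,4,6-trifluoro-3,5-dimethylphenyl)hexadec-2-en-3-olate (chelated diketonate, not isolated) | CCCCCCCCCCCCC/C(O[Li])=C/C(=O)c1c(F)c(C)c(F)c(C)c1F | intermediate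
14 | 1-(2,4,6-trifluoro-3,5-dimethylphenyl)hexadecane-1,3-dione | CCCCCCCCCCCCCC(=O)CC(=O)c1c(F)c(C)c(F)c(C)c1F | intermediate
15 | potassium (Z)-1-oxo-1-(2,4,6-trifluoro-3,5-dimethylphenyl)hexadec-2-en-3-olate (not isolated) | CCCCCCCCCCCCC/C(O[K])=C/C(=O)c1c(F)c(C)c(F)c(C)c1F | intermediate
16 | potassium 5,7,8a-trifluoro-6,8-dimethyl-2-tridecyl-8aH-chromen-4-olate (racemic, transient, not isolated) | CCCCCCCCCCCCCC1=CC([O-])=C2C(F)=C(C)C(F)=C(C)C2(F)O1.[K+] | intermediate
17 | 5,7-difluoro-6,8-dimethyl-2-tridecyl-4H-chromen-4-one | CCCCCCCCCCCCCc1cc(=O)c2c(F)c(C)c(F)c(C)c2o1 | intermediate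
18 | sodium methoxide | [Na+].[O-]C | starting material
19 | 7-fluoro-5-methoxy-6,8-dimethyl-2-tridecyl-4H-chromen-4-one (not isolated) | CCCCCCCCCCCCCc1cc(=O)c2c(OC)c(C)c(F)c(C)c2o1 | intermediate
20 | 5-fluoro-7-methoxy-6,8-dimethyl-2-tridecyl-4H-chromen-4-one (not isolated) | CCCCCCCCCCCCCc1cc(=O)c2c(F)c(C)c(OC)c(C)c2o1 | intermediate
21 | 5,7-dimethoxy-6,8-dimethyl-2-tridecyl-4H-chromen-4-one | CCCCCCCCCCCCCc1cc(=O)c2c(OC)c(C)c(OC)c(C)c2o1 | intermediate
22 | 5,7-bis[(dibromoboranyl)oxy]-6,8-dimethyl-2-tridecyl-4H-chromen-4-one (simplest formulation, not isolated) | CCCCCCCCCCCCCc1cc(=O)c2c(OB(Br)Br)c(C)c(OB(Br)Br)c(C)c2o1 | intermediate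
23 | 5,7-dihydroxy-6,8-dimethyl-2-tridecyl-4H-chromen-4-one | CCCCCCCCCCCCCc1cc(=O)c2c(O)c(C)c(O)c(C)c2o1 | target

Total step count: 6
Longest linear sequence: 6 steps (1 → 23)

Steps most likely to fail

Step 4 (key step). The delocalised, weakly nucleophilic diketonate may close slowly, so that attack of one enolate on the activated para C–F bond of another molecule (oligomer formation) or retro-Claisen cleavage by traces of water takes over. The fallback uses known chemistry and closes the pyranone by acid-catalysed cyclodehydration, forming O1–C2 last; it sets out from 6 and comes back to the route at 23. Lithiation of 6 as in step 2 (through 8) and quenching with DMF should give 2,4,6-trifluoro-3,5-dimethylbenzaldehyde F1. In this non-enolisable, strongly activated aldehyde all three fluorides are exchanged with NaOMe in MeOH–THF at reflux to give 2,4,6-trimethoxy-3,5-dimethylbenzaldehyde F2. The kinetic lithium enolate of pentadecan-2-one (LiN(i-Pr)2, THF, −78 °C) adds to F2 to give the racemic aldol 1-hydroxy-1-(2,4,6-trimethoxy-3,5-dimethylphenyl)hexadecan-3-one F3, and Dess–Martin periodinane oxidises it to 1-(2,4,6-trimethoxy-3,5-dimethylphenyl)hexadecane-1,3-dione F4. BBr3 in CH2Cl2 removes the three methyl groups to give 1-(2,4,6-trihydroxy-3,5-dimethylphenyl)hexadecane-1,3-dione F5, which is not isolated; warming with HCl in acetic acid cyclises it, and because the triphenol ring is symmetric either ortho hydroxyl gives 23.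

Step 5. Exchange of the second fluoride, above all the one at C7 between two methyl groups, may be slower than deprotonation of the C2 side chain or methoxide addition at C2, so that conversion stalls or the pyranone is degraded. The fallback changes the oxygen donor and the way it is unmasked, so that neither methoxide in DMSO nor BBr3 is needed; it sets out from 17 and comes back at 23. Benzyl alcohol in excess with NaH in THF–DMF at 70 °C, a medium rich in the parent alcohol, should give 5,7-bis(benzyloxy)-6,8-dimethyl-2-tridecyl-4H-chromen-4-one F6, and hydrogenolysis (H2, Pd/C, EtOAc, rt) cleaves both benzyl ethers to give 23. If alkoxide exchange on the chromone fails whatever the alkoxide, the detour given for step 4 avoids it altogether.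

Step 3. O-acylation of the lithium enolate and a second acylation of the product may compete with the desired C-acylation. The fallback replaces the acylation by an aldol addition and an oxidation; it sets out from 10 and comes back at 14. Enolisation of 10 with LiN(i-Pr)2 in THF at −78 °C and addition of tetradecanal should give the racemic aldol 3-hydroxy-1-(2,4,6-trifluoro-3,5-dimethylphenyl)hexadecan-1-one F7, quenched cold so that the alkoxide cannot displace fluoride; Dess–Martin periodinane in CH2Cl2 then oxidises it to 14.

Further compounds
F1 | step 4 | 2,4,6-trifluoro-3,5-dimethylbenzaldehyde | O=Cc1c(F)c(C)c(F)c(C)c1F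
F2 | step 4 | 2,4,6-trimethoxy-3,5-dimethylbenzaldehyde | O=Cc1c(OC)c(C)c(OC)c(C)c1OC
F3 | step 4 | 1-hydroxy-1-(2,4,6-trimethoxy-3,5-dimethylphenyl)hexadecan-3-one (racemic) | CCCCCCCCCCCCCC(=O)CC(O)c1c(OC)c(C)c(OC)c(C)c1OC
F4 | step 4 | 1-(2,4,6-trimethoxy-3,5-dimethylphenyl)hexadecane-1,3-dione | CCCCCCCCCCCCCC(=O)CC(=O)c1c(OC)c(C)c(OC)c(C)c1OC
F5 | step 4 | 1-(2,4,6-trihydroxy-3,5-dimethylphenyl)hexadecane-1,3-dione | CCCCCCCCCCCCCC(=O)CC(=O)c1c(O)c(C)c(O)c(C)c1O
F6 | step 5 | 5,7-bis(benzyloxy)-6,8-dimethyl-2-tridecyl-4H-chromen-4-one | CCCCCCCCCCCCCc1cc(=O)c2c(OCc3ccccc3)c(C)c(OCc3ccccc3)c(C)c2o1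
F7 | step 3 | 3-hydroxy-1-(2,4,6-trifluoro-3,5-dimethylphenyl)hexadecan-1-one (racemic) | CCCCCCCCCCCCCC(O)CC(=O)c1c(F)c(C)c(F)c(C)c1F
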